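**Plan**

1. Retrosynthesis: the O-acetyl group, the C8–C17 bond (carbonylation of a C8 bromide) and the C9–C11 bond (alkylation with dienyl bromide 18) are cut first. This leads back to trans-decalin-6,8-dione 15 and, one oxidation level lower, to decalone 11. Then C4–C5 (ring A), C10–C20 and C10–C1 are cut, back to 3-ethoxycyclohexenone.
2. Enabling feature: the quaternary gem-dimethyl carbon C4 of ring A is bonded to ring-fusion C5, and C5 is α to the C6 oxygen of ring B. C4–C5 is therefore the bond between a tertiary C4 cation and the C5 end of a C5=C6 enol silane.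
3. Forward: ring B is bought, and the C1–C4 chain and C20 are put on C10. Ring A closes onto ring B in step 4, ring B is oxidised to the 6,8-dione, and then C9, C8 and C6 are dressed in that order.
4. Stereochemistry: C10 comes from a ligand-controlled copper conjugate methylation. C5 closes cis for geometric reasons and is turned trans by base equilibration with recycling. C9 is set by axial kinetic protonation anti to C20, C6 by hydride attack anti to the two axial methyl groups, and 12E by the commercial E-enynol.

Key step: step 4

Remark: labdane numbering is used for all bicyclic compounds, "syn" and "anti" refer to the C10 methyl group (C20), and the 1,3-diones are written as diketo tautomers although they are largely enolised.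

Step 1
Reactants: 1 3-ethoxycyclohex-2-en-1-one; 2 5-bromo-2-methylpent-1-ene
Product: 5 3-(4-methylpent-4-en-1-yl)cyclohex-2-en-1-one, via Grignard reagent 3 (not isolated), via tertiary carbinol 4 (not isolated)
Conditions: Mg, THF, reflux; 1, THF, 0 °C; then 1 M HCl, rt
Reagents that add atoms: water, O
Why: Stork–Danheiser sequence, in which 1,2-addition of the Grignard reagent to the vinylogous ester and acid-induced loss of water and ethanol transpose the carbonyl group and place the C1–C4 chain on the future C10.

Step 2
Reactants: 5 3-(4-methylpent-4-en-1-yl)cyclohex-2-en-1-one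
Product: 6 3-(4-chloro-4-methylpentyl)cyclohex-2-en-1-one
Conditions: HCl (g), CH2Cl2, 0 °C
Reagents that add atoms: hydrogen chloride, Cl
Why: Markovnikov hydrochlorination of the 1,1-disubstituted alkene stores the C4 cation as a tertiary chloride at a stage where the only other π system is an electron-poor enone that HCl should leave untouched.

Step 3
Reactants: 6 3-(4-chloro-4-methylpentyl)cyclohex-2-en-1-one; 7 trimethylaluminium
Product: 9 {[(3R)-3-(4-chloro-4-methylpentyl)-3-methylcyclohex-1-en-1-yl]oxy}triethylsilane, via aluminium enolate 8 (not isolated)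
Conditions: CuTC (2 mol %), chiral phosphoramidite L* (4 mol %), Me3Al, Et2O, −30 °C; then TESOTf, −30 → 0 °C; cold aq NaHCO3
Reagents that add atoms: trimethylaluminium (7), C[Al](C)C; triethylsilyl trifluoromethanesulfonate, CC[Si](CC)(CC)OS(=O)(=O)C(F)(F)F
Why: Copper-catalysed asymmetric conjugate addition of Me3Al to a β-substituted cyclohexenone creates the C10 quaternary centre under ligand control (the ligand enantiomer is chosen for the R product), ether-complexed Me3Al should not ionise the tertiary chloride, and the silyl triflate traps the aluminium enolate regiospecifically as the C5=C6 enol silane.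

Step 4
Reactants: 9 {[(3R)-3-(4-chloro-4-methylpentyl)-3-methylcyclohex-1-en-1-yl]oxy}triethylsilane
Product: 10 cis-4,4,10-trimethyldecalin-6-one (H5 syn to C20)
Conditions: TiCl4 (1.1 equiv), CH2Cl2, −78 → −40 °C; cold aq NaHCO3
Reagents that add atoms: none
Why: TiCl4 takes chloride from the tertiary C4–Cl bond, C5 of the enol silane captures the resulting C4 cation, and chloride then removes the silyl group from the C6 oxocarbenium ion, which leaves the ketone and Et3SiCl. The closest known reaction is the Lewis-acid-mediated α-tert-alkylation of silyl enol ethers by tertiary alkyl chlorides, known in inter- and intramolecular form and itself a member of the cation–olefin cyclisations that end on an enol silane. Ring A closes as a six-membered ring through a chair-like array in which the C5=C6 bond stays outside the new ring (6-enol-exo) and the cationic carbon becomes a ring member. C5 is the only new stereocentre and the tether controls it: the chain leaves C10 pseudo-equatorially and can reach the π lobe of C5 only on its own side of ring B, anti to the pseudo-axial C10 methyl, so C4 enters axially on ring B and the cis-decalone is the kinetic product, which step 5 corrects. The step needs C5 rather than C7 as nucleophile and a cation that arises without Brønsted acid: the enol silane regiochemistry is fixed by step 3 and C7 could only close a bridged eight-membered ring, while storing the proton as HCl in step 2 avoids protonation of the enol silane, which is far faster than that of a 1,1-dialkyl alkene.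

Step 5
Reactants: 10 cis-4,4,10-trimethyldecalin-6-one
Product: 11 trans-4,4,10-trimethyldecalin-6-one (H5 anti to C20)
Conditions: NaOMe (cat.), MeOH, rt; chromatography, recovered 10 equilibrated again
Reagents that add atoms: none
Why: Base-catalysed epimerisation α to the ketone interconverts the two ring fusions, which are expected to lie close in energy as in other 10-methyl-1-decalones, so the trans isomer (both ring-A bonds equatorial on ring B) is collected and the remainder is recycled.

Step 6
Reactants: 11 trans-4,4,10-trimethyldecalin-6-one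
Product: 13 trans-4,4,10-trimethyldecal-7-en-6-one, via silyl enol ether 12 (not isolated)
Conditions: LDA, THF, −78 °C; TMSCl; then Pd(OAc)2 (1 equiv), MeCN, rt
Reagents that add atoms: none
Why: Saegusa–Ito oxidation, in which kinetic deprotonation takes the open C7–H and not the C5–H flanked by two quaternary carbons, so the ring fusion is not touched and only the C7–C8 bond can be desaturated.

Step 7
Reactants: 13 trans-4,4,10-trimethyldecal-7-en-6-one
Product: 14 7,8-epoxy-trans-4,4,10-trimethyldecalin-6-one (epoxide anti to C20)
Conditions: 30% H2O2, NaOH (cat.), MeOH, 0 °C, short contact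
Reagents that add atoms: hydrogen peroxide, OO
Why: Weitz–Scheffer epoxidation of an unhindered cis-disubstituted enone, in which hydroperoxide should add anti to C20 but either face serves because both new centres vanish in step 8.

Step 8
Reactants: 14 7,8-epoxy-trans-4,4,10-trimethyldecalin-6-one
Product: 15 trans-4,4,10-trimethyldecalin-6,8-dione
Conditions: Pd(PPh3)4 (cat.), dppe (cat.), toluene, 100 °C
Reagents that add atoms: none
Why: Palladium(0)-catalysed isomerisation of an α,β-epoxy ketone to the 1,3-diketone, which needs only the C8–H that this epoxide carries.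

Step 9
Reactants: 16 (E)-3-methylpent-2-en-4-yn-1-ol
Product: 17 (E)-3-methylpenta-2,4-dien-1-ol
Conditions: H2 (1 atm), Lindlar catalyst, quinoline, MeOH, 0 °C
Reagents that add atoms: none
Why: Lindlar semi-hydrogenation of the terminal alkyne should stop at the vinyl group and leave the E trisubstituted alkene as it is.

Step 10
Reactants: 17 (E)-3-methylpenta-2,4-dien-1-ol
Product: 18 (E)-5-bromo-3-methylpenta-1,3-diene
Conditions: PBr3, Et2O, −10 °C; used at once
Reagents that add atoms: phosphorus tribromide, BrP(Br)Br
Why: PBr3 converts the primary allylic alcohol into the bromide by SN2 displacement at low temperature with retention of the E geometry.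

Step 11
Reactants: 15 trans-4,4,10-trimethyldecalin-6,8-dione; 18 (E)-5-bromo-3-methylpenta-1,3-diene
Product: 20 9-epi-9-[(2E)-3-methylpenta-2,4-dien-1-yl]-trans-4,4,10-trimethyldecalin-6,8-dione (C11 anti to C20), via dilithium dianion 19 (not isolated)
Conditions: LDA (2.3 equiv), THF–DMPU, −78 → 0 °C; 18, −78 → −20 °C; 1 M HCl
Reagents that add atoms: none
Why: γ-Alkylation of a β-diketone dianion, in which the second deprotonation takes the less hindered C9–H rather than C5–H, the terminal carbanion is the most nucleophilic site, and the allylic bromide enters on the axial trajectory anti to C20, which gives the 9-epimer.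

Step 12
Reactants: 20 9-epi-9-[(2E)-3-methylpenta-2,4-dien-1-yl]-trans-4,4,10-trimethyldecalin-6,8-dione
Product: 22 9-[(2E)-3-methylpenta-2,4-dien-1-yl]-trans-4,4,10-trimethyldecalin-6,8-dione (C11 syn to C20), via bis(silyl) dienol ether 21 (not isolated)
Conditions: TMSOTf (3 equiv), Et3N (4 equiv), CH2Cl2, 0 °C → rt; pentane filtration; then 1 M HCl–THF, −20 °C
Reagents that add atoms: none
Why: Double soft enolisation of a 1,3-diketone should give under equilibrating conditions the 1,3-bis(silyloxy)diene with the less strained C8=C9 bond, and its doubly activated terminal carbon C9 is then protonated kinetically on the axial face anti to C20 of the rigid trans-decalin, so that C11 ends syn to C20 as in the target.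

Step 13
Reactants: 22 9-[(2E)-3-methylpenta-2,4-dien-1-yl]-trans-4,4,10-trimethyldecalin-6,8-dione
Product: 23 8-bromo-9-[(2E)-3-methylpenta-2,4-dien-1-yl]-trans-4,4,10-trimethyldecal-7-en-6-one
Conditions: Ph3PBr2, Et3N, CH2Cl2, 0 °C → rt
Reagents that add atoms: dibromotriphenylphosphorane, BrP(Br)(c1ccccc1)(c1ccccc1)c1ccccc1
Why: Phosphonium activation of the enol and addition–elimination of bromide (the standard conversion of cyclic 1,3-diones into β-bromo enones) should take place at C8, because a tetrahedral intermediate at C6 would press its oxygen against both axial methyl groups (C19 and C20) and one at C8 only against C20.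

Step 14
Reactants: 23 8-bromo-9-[(2E)-3-methylpenta-2,4-dien-1-yl]-trans-4,4,10-trimethyldecal-7-en-6-one
Product: 24 8-bromo-9-[(2E)-3-methylpenta-2,4-dien-1-yl]-trans-4,4,10-trimethyldecal-7-en-6-ol (6-OH axial and syn to C20)
Conditions: NaBH4, CeCl3·7H2O, MeOH, −20 °C
Reagents that add atoms: none
Why: Luche reduction gives 1,2-attack on the β-bromo enone, and hydride arrives on the face anti to the axial C19 and C20 methyl groups, which sets the axial C6 alcohol and at the same time removes the acidity of C5–H and C9–H.

Step 15
Reactants: 24 8-bromo-9-[(2E)-3-methylpenta-2,4-dien-1-yl]-trans-4,4,10-trimethyldecal-7-en-6-ol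
Product: 25 6-hydroxylabda-7,12E,14-trien-17-oic acid (5R,6S,9S,10S)
Conditions: Pd(OAc)2 (cat.), dppf (cat.), CO (1 atm), Et3N, DMF–H2O, 70 °C; then dilute citric acid
Reagents that add atoms: carbon monoxide, [C-]#[O+]; water, O
Why: Palladium-catalysed hydroxycarbonylation of an alkenyl bromide installs C17 as the free acid without moving the C7=C8 bond, and the C6 hydroxyl cannot lactonise because it lies trans to C17 across the ring double bond.

Step 16
Reactants: 25 6-hydroxylabda-7,12E,14-trien-17-oic acid
Product: 27 6-acetoxylabda-7,12E,14-trien-17-oic acid (5R,6S,9S,10S; CNP0294871.1), via mixed anhydride 26 (not isolated)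
Conditions: Ac2O, DMAP, pyridine, 40 °C; then H2O–THF, rt
Reagents that add atoms: acetic anhydride, CC(=O)OC(C)=O
Why: DMAP-catalysed acetylation of the hindered axial alcohol also turns the acid into a mixed anhydride, which water should cleave at the less hindered acetyl carbonyl during work-up.

**Compound list**

1 | 3-ethoxycyclohex-2-en-1-one | CCOC1=CC(=O)CCC1 | starting material
2 | 5-bromo-2-methylpent-1-ene | C=C(C)CCCBr | starting material
3 | (4-methylpent-4-en-1-yl)magnesium bromide | C=C(C)CCC[Mg]Br | intermediate (not isolated)
4 | 3-ethoxy-1-(4-methylpent-4-en-1-yl)cyclohex-2-en-1-ol, racemic | C=C(C)CCCC1(O)C=C(OCC)CCC1 | intermediate (not isolated)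
5 | 3-(4-methylpent-4-en-1-yl)cyclohex-2-en-1-one | C=C(C)CCCC1=CC(=O)CCC1 | intermediate
6 | 3-(4-chloro-4-methylpentyl)cyclohex-2-en-1-one | CC(C)(Cl)CCCC1=CC(=O)CCC1 | intermediate
7 | trimethylaluminium | C[Al](C)C | starting material
8 | dimethylaluminium enolate of (R)-3-(4-chloro-4-methylpentyl)-3-methylcyclohexanone (C5=C6) | CC(C)(Cl)CCC[C@]1(C)C=C(O[Al](C)C)CCC1 | intermediate (not isolated)
9 | {[(3R)-3-(4-chloro-4-methylpentyl)-3-methylcyclohex-1-en-1-yl]oxy}triethylsilane | CC(C)(Cl)CCC[C@]1(C)C=C(O[Si](CC)(CC)CC)CCC1 | intermediate
10 | cis-4,4,10-trimethyldecalin-6-one, (4aS,8aS)-4a,8,8-trimethyloctahydronaphthalen-1(2H)-one | C1CCC(=O)[C@H]2C(C)(C)CCC[C@@]12C | intermediate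
11 | trans-4,4,10-trimethyldecalin-6-one, (4aS,8aR)-4a,8,8-trimethyloctahydronaphthalen-1(2H)-one | C1CCC(=O)[C@@H]2C(C)(C)CCC[C@@]12C | intermediate
12 | 6-(trimethylsilyloxy)-trans-4,4,10-trimethyldecal-6-ene | C1CC=C(O[Si](C)(C)C)[C@@H]2C(C)(C)CCC[C@@]12C | intermediate (not isolated)
13 | trans-4,4,10-trimethyldecal-7-en-6-one | C1C=CC(=O)[C@@H]2C(C)(C)CCC[C@@]12C | intermediate
14 | 7,8-epoxy-trans-4,4,10-trimethyldecalin-6-one, epoxide anti to C20 | C1[C@H]3O[C@H]3C(=O)[C@@H]2C(C)(C)CCC[C@@]12C | intermediate
15 | trans-4,4,10-trimethyldecalin-6,8-dione | C1C(=O)CC(=O)[C@@H]2C(C)(C)CCC[C@@]12C | intermediate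
16 | (E)-3-methylpent-2-en-4-yn-1-ol | C#C/C(C)=C/CO | starting material
17 | (E)-3-methylpenta-2,4-dien-1-ol | C=C/C(C)=C/CO | intermediate
18 | (E)-5-bromo-3-methylpenta-1,3-diene | C=C/C(C)=C/CBr | intermediate
19 | dilithium 6,8-bis(enolate) of 15 (C6=C7 and C8=C9) | C1=C([O-])C=C([O-])[C@@H]2C(C)(C)CCC[C@@]12C.[Li+].[Li+] | intermediate (not isolated)
20 | 9-epi-9-[(2E)-3-methylpenta-2,4-dien-1-yl]-trans-4,4,10-trimethyldecalin-6,8-dione, C11 anti to C20 | C=C/C(C)=C/C[C@H]1C(=O)CC(=O)[C@@H]2C(C)(C)CCC[C@@]12C | intermediate
21 | 6,8-bis(trimethylsilyloxy)-9-[(2E)-3-methylpenta-2,4-dien-1-yl]-trans-4,4,10-trimethyldecala-6,8-diene | C=C/C(C)=C/CC1=C(O[Si](C)(C)C)C=C(O[Si](C)(C)C)[C@@H]2C(C)(C)CCC[C@@]12C | intermediate (not isolated)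
22 | 9-[(2E)-3-methylpenta-2,4-dien-1-yl]-trans-4,4,10-trimethyldecalin-6,8-dione, C11 syn to C20 | C=C/C(C)=C/C[C@@H]1C(=O)CC(=O)[C@@H]2C(C)(C)CCC[C@@]12C | intermediate
23 | 8-bromo-9-[(2E)-3-methylpenta-2,4-dien-1-yl]-trans-4,4,10-trimethyldecal-7-en-6-one, C11 syn to C20 | C=C/C(C)=C/C[C@@H]1C(Br)=CC(=O)[C@@H]2C(C)(C)CCC[C@@]12C | intermediate
24 | 8-bromo-9-[(2E)-3-methylpenta-2,4-dien-1-yl]-trans-4,4,10-trimethyldecal-7-en-6-ol, 6-OH and C11 syn to C20 | C=C/C(C)=C/C[C@@H]1C(Br)=C[C@H](O)[C@@H]2C(C)(C)CCC[C@@]12C | intermediate
25 | (5R,6S,9S,10S)-6-hydroxylabda-7,12E,14-trien-17-oic acid | C=C/C(C)=C/C[C@@H]1C(C(=O)O)=C[C@H](O)[C@@H]2C(C)(C)CCC[C@@]12C | intermediate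
26 | acetic 6-acetoxylabda-7,12E,14-trien-17-oic anhydride | C=C/C(C)=C/C[C@@H]1C(C(=O)OC(C)=O)=C[C@H](OC(C)=O)[C@@H]2C(C)(C)CCC[C@@]12C | intermediate (not isolated)
27 | (5R,6S,9S,10S)-6-acetoxylabda-7,12E,14-trien-17-oic acid | C=C/C(C)=C/C[C@@H]1C(C(=O)O)=C[C@H](OC(C)=O)[C@@H]2C(C)(C)CCC[C@@]12C | target

Total step count: 16. Longest linear sequence: 14 (steps 1–8 and 11–16).

**The three steps most likely to fail**

**Step 4.** Loss of a proton from the C4 cation, followed by protodesilylation of the enol silane by the HCl so released, may outrun bond formation at C5, which sits between a quaternary carbon and the siloxy carbon.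
The fallback sets out from 5. The copper-catalysed methyl addition of step 3 is run on 5 with an aqueous quench and should give (S)-3-methyl-3-(4-methylpent-4-en-1-yl)cyclohexan-1-one F1. The C4–C5 bond is then closed by cationic gold(I)-catalysed intramolecular hydroalkylation of the alkene by the ketone (IPrAuCl, AgClO4, toluene, 90 °C).
In that reaction the metal activates the alkene at its substituted carbon and the small equilibrium share of the C5 enol is the nucleophile, so no free cation and no acid-labile enol silane are involved. C7 cannot reach the alkene. The fallback comes back to the route at 10, which enters step 5.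

**Step 12.** Enolisation of 20 towards C5 instead of C9 would leave C9 unchanged and put the ring fusion at risk. Protonation of the diene without facial preference would give back a mixture of C9 epimers.
The fallback sets out from 20. O-Methylation with trimethylsilyldiazomethane should give both vinylogous methyl esters. The 9-epi-6-methoxy-9-dienyl-trans-decal-6-en-8-one F2 is separated, and the 9-epi-8-methoxy-9-dienyl-trans-decal-7-en-6-one F3 is hydrolysed back to 20 with dilute acid.
In F2 the C9–H is the only α′ proton, so LDA should form the cross-conjugated C8=C9 enolate. A quench at −78 °C with a hindered phenol delivers the proton on the axial face anti to C20 and should give 6-methoxy-9-dienyl-trans-decal-6-en-8-one F4 with C11 syn to C20. Hydrolysis with 1 M HCl–THF comes back to the route at 22.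

**Step 11.** Slow C-alkylation at the neopentyl-type C9 carbanion would let proton transfer, C7- or O-alkylation, and base-induced loss of HBr from 18 compete.
The fallback sets out from 15 and replaces the strongly basic dianion by its neutral equivalent. TMSOTf and Et3N should give 6,8-bis(trimethylsilyloxy)-trans-4,4,10-trimethyldecala-6,8-diene F5. ZnBr2 (cat.) in CH2Cl2 then ionises the allylic bromide 18, which is captured by the terminal carbon C9 of the bis(silyloxy)diene, the usual site of attack in such dienes. Aqueous work-up removes the remaining silyl group and comes back to the route at 20.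

**Further compounds**

F1 | step 4 | (S)-3-methyl-3-(4-methylpent-4-en-1-yl)cyclohexan-1-one | C=C(C)CCC[C@]1(C)CC(=O)CCC1
F2 | step 12 | 9-epi-6-methoxy-9-[(2E)-3-methylpenta-2,4-dien-1-yl]-trans-4,4,10-trimethyldecal-6-en-8-one | C=C/C(C)=C/C[C@H]1C(=O)C=C(OC)[C@@H]2C(C)(C)CCC[C@@]12C
F3 | step 12 | 9-epi-8-methoxy-9-[(2E)-3-methylpenta-2,4-dien-1-yl]-trans-4,4,10-trimethyldecal-7-en-6-one | C=C/C(C)=C/C[C@H]1C(OC)=CC(=O)[C@@H]2C(C)(C)CCC[C@@]12C
F4 | step 12 | 6-methoxy-9-[(2E)-3-methylpenta-2,4-dien-1-yl]-trans-4,4,10-trimethyldecal-6-en-8-one, C11 syn to C20 | C=C/C(C)=C/C[C@@H]1C(=O)C=C(OC)[C@@H]2C(C)(C)CCC[C@@]12C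
F5 | step 11 | 6,8-bis(trimethylsilyloxy)-trans-4,4,10-trimethyldecala-6,8-diene | C1=C(O[Si](C)(C)C)C=C(O[Si](C)(C)C)[C@@H]2C(C)(C)CCC[C@@]12C
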